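Eudesmane numbering is used for all bicyclic compounds: ring A = C1–C5 + C10, ring B = C5–C10; C4 bears OH and CH3, C6 the ester oxygen, C7 the isopropyl group, C10 the angular CH3.

**Plan**
- Retrosynthetic cuts, in order: the C6–O acyl bond (isoferulic acid); C6–H (back to a 6-ketone, a helper oxidation level that is reduced away later); the C4–C5 and C10–CH3 bonds together in one operation; the C10–C1 bond, leading to 4-isopropylcyclohexanone and a masked 4-oxopentyl Grignard reagent.
- Feature used: with C6 as a ketone, C10 (quaternary, angular CH3) is its β-carbon and C5 its α-carbon, and C5 is bonded to the carbinol carbon C4. The 4-hydroxy-6-oxo unit with the C10 methyl is therefore the product of methyl conjugate addition to a C5=C10 enone followed by aldol addition of the C5 enolate to a C4 methyl ketone held on the three-carbon tether C1–C2–C3 from C10.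
- Forward order: ring B is bought; the side chain is attached and the carbonyl transposed next to the isopropyl-bearing carbon; ring A (C10–C1–C2–C3–C4–C5) is closed last by the tandem conjugate methylation–aldol addition; then C6 reduction, esterification and phenol release.
- Stereochemistry: C10 from the chiral copper catalyst; C4, C5 and C7 by base equilibration relative to C10 (C5 and C7 are α to the C6 ketone, C4 is retro-aldol labile); C6 by hydride attack anti to the axial 10-CH3; the E alkene comes from isoferulic acid.

Key step: step 5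

Assumption: the (R,R)-phosphoramidite is taken to be the antipode that delivers CH3 to the Si face of the β-carbon of the enone entering the key step; if the sense of induction is the opposite, the (S,S)-ligand is used and nothing else changes.

Step 1
Reactants: 1 4-(propan-2-yl)cyclohexan-1-one
Product: 2 (±)-4-(propan-2-yl)cyclohex-2-en-1-one (cryptone)
Conditions: Pd(DMSO)2(O2CCF3)2 (5 mol %), O2 (1 atm), AcOH, 80 °C
Reagents that add atoms: none
Why: Aerobic α,β-dehydrogenation of a cyclohexanone at divalent palladium (enolate palladation, β-hydride elimination, reoxidation by O2) is established for 4-substituted cyclohexanones and should stop at the enone; the substrate is symmetric, so one racemic enone results and no stereocentre of the target is set.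

Step 2
Reactants: 2 (±)-4-(propan-2-yl)cyclohex-2-en-1-one; 3 2-(3-chloropropyl)-2-methyl-1,3-dioxolane
Product: 5 1-[3-(2-methyl-1,3-dioxolan-2-yl)propyl]-4-(propan-2-yl)cyclohex-2-en-1-ol (racemic; both diastereomers), via Grignard reagent 4 (not isolated)
Conditions: 3, Mg, THF, 50 °C; then 2, THF, −78 → 0 °C; sat. aq. NH4Cl
Reagents that add atoms: none
Why: Grignard 1,2-addition of an alkylmagnesium chloride to a cyclohex-2-enone at low temperature; the configuration of the new carbinol carbon is irrelevant because this carbon becomes sp2 in step 3.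

Step 3
Reactants: 5 1-[3-(2-methyl-1,3-dioxolan-2-yl)propyl]-4-(propan-2-yl)cyclohex-2-en-1-ol
Product: 6 (±)-3-[3-(2-methyl-1,3-dioxolan-2-yl)propyl]-6-(propan-2-yl)cyclohex-2-en-1-one
Conditions: [C5H5NH][CrO3Cl] (2 equiv), Celite, CH2Cl2, 23 °C
Reagents that add atoms: pyridinium chlorochromate, [O-][Cr](=O)(=O)Cl.c1cc[nH+]cc1 (supplies the carbonyl oxygen)
Why: Babler–Dauben oxidative 1,3-transposition: the tertiary allylic chromate ester undergoes a [3,3] shift and the secondary allylic chromate is oxidised by hexavalent chromium, which places the carbonyl next to the isopropyl-bearing carbon (future C6 and C7) and the side chain on the β-carbon (future C10); the dioxolane should survive.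

Step 4
Reactants: 6 (±)-3-[3-(2-methyl-1,3-dioxolan-2-yl)propyl]-6-(propan-2-yl)cyclohex-2-en-1-one
Product: 7 (±)-3-(4-oxopentyl)-6-(propan-2-yl)cyclohex-2-en-1-one
Conditions: HCl (1 M aq.), THF, 23 °C
Reagents that add atoms: water, O
Why: Acid-catalysed hydrolysis of a ketone dioxolane; dilute acid at room temperature should leave the enone untouched.

Step 5
Reactants: 7 (±)-3-(4-oxopentyl)-6-(propan-2-yl)cyclohex-2-en-1-one
Product: 9 (10R)-4-hydroxyeudesman-6-one (mixture of epimers at C4/C5/C7), via aluminium enolate 8 (not isolated)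
Conditions: Cu(O2CC4H3S) (5 mol %), (R,R)-N,N-bis(1-phenylethyl)dibenzo[d,f][1,3,2]dioxaphosphepin-6-amine (10 mol %), AlMe3 (3 equiv), Et2O, −30 → 0 °C; sat. aq. NH4Cl
Reagents that add atoms: trimethylaluminium, C[Al](C)C
Why: Proposed new method: the monovalent copper–phosphoramidite catalyst transfers CH3 from AlMe3 to C10 (the enone β-carbon) by way of a π-complex and a trivalent copper intermediate, and reductive elimination leaves the dimethylaluminium enolate 8 with its double bond fixed at C5=C6; on warming, C5 adds to the AlMe3-activated methyl ketone C4 through a closed six-membered (Zimmerman–Traxler) array and closes ring A by a 6-(enolexo)-exo-trig aldol addition. The closest known reaction types are the copper-catalysed asymmetric conjugate addition of AlMe3 to 3-alkylcyclohex-2-enones with trapping of the aluminium enolate, and the copper-catalysed conjugate addition–aldol cyclization of enones carrying a tethered ketone with dialkylzincs; their combination on a β,β-disubstituted cyclic enone that forms a quaternary carbon has not been shown. C10 is set by the catalyst (CH3 to the Si face of C3 of 7) and is the only stereocentre the route keeps from this step. C5 and C4 arise from the chair-like closed transition state, which is expected to give mainly the cis-fused ketol, and C7 enters as both epimers; all three are left to step 6. The step needs 1,4- over 1,2-methyl transfer and reaction at the enone in preference to the saturated ketone, which copper catalysis in Et2O at −30 °C should secure because AlMe3 alone adds to neither carbonyl at a useful rate there and the enone is the only conjugated acceptor. It also needs the fused over the bridged aldol mode, which the substrate secures because the enolate is generated regiospecifically at C5, five atoms from C4, and no enolate of the side-chain ketone is formed.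

Step 6
Reactants: 9 (10R)-4-hydroxyeudesman-6-one (mixture of epimers at C4/C5/C7)
Product: 10 (4S,5R,7S,10R)-4-hydroxyeudesman-6-one (4β-OH; 5α-H; 7β-isopropyl; 10β-CH3)
Conditions: NaOMe (0.3 equiv), MeOH, 23 °C
Reagents that add atoms: none
Why: Base equilibration (enolisation at C5 and C7, retro-aldol/aldol at C4) should funnel all isomers into the trans-fused ketol with equatorial 7-isopropyl, equatorial 4α-CH3 and axial 4β-OH hydrogen-bonded to the C6 carbonyl, because the C4 epimer would place 4-CH3 and 10-CH3 syn-diaxial and trans-fused 6-oxodecalins with an angular methyl are the stable isomers; C4, C5 and C7 are thereby set relative to C10 under thermodynamic control.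

Step 7
Reactants: 10 (4S,5R,7S,10R)-4-hydroxyeudesman-6-one
Product: 11 (4S,5S,6R,7S,10R)-eudesmane-4,6-diol (4β,6β-diol)
Conditions: NaBH4, MeOH, −20 → 0 °C
Reagents that add atoms: none
Why: Hydride reduction of a conformationally fixed cyclohexanone: the axial β trajectory at C6 is blocked by the syn-axial 10-CH3 and 4-OH, so hydride should enter from the α face (equatorial attack) and give the axial 6β-alcohol, as in the NaBH4 reduction of 6-oxo-5α-steroids.

Step 8
Reactants: 12 isoferulic acid, (E)-3-(3-hydroxy-4-methoxyphenyl)prop-2-enoic acid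
Product: 14 (E)-3-[3-(tert-butyldimethylsilyloxy)-4-methoxyphenyl]prop-2-enoic acid, via bis-silyl derivative 13 (not isolated)
Conditions: TBSCl (2.3 equiv), imidazole, DMF, 23 °C; then AcOH/THF/H2O, 23 °C
Reagents that add atoms: tert-butyldimethylsilyl chloride, CC(C)(C)[Si](C)(C)Cl
Why: Silylation of phenol and acid followed by selective hydrolysis of the labile silyl ester should leave the aryl silyl ether; the E alkene is not touched.

Step 9
Reactants: 14 (E)-3-[3-(tert-butyldimethylsilyloxy)-4-methoxyphenyl]prop-2-enoic acid; 11 (4S,5S,6R,7S,10R)-eudesmane-4,6-diol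
Product: 16 (4S,5S,6R,7S,10R)-4-hydroxyeudesman-6-yl (E)-3-[3-(tert-butyldimethylsilyloxy)-4-methoxyphenyl]prop-2-enoate, via mixed anhydride 15 (not isolated)
Conditions: 14, 2,4,6-Cl3C6H2COCl, Et3N, toluene, 23 °C; then 11, DMAP, toluene, 80 °C
Reagents that add atoms: none
Why: Yamaguchi esterification: DMAP attacks the mixed anhydride at the less hindered cinnamoyl carbonyl and the acylpyridinium should acylate the secondary 6β-OH, while the tertiary 4β-OH does not react; no stereocentre is touched.

Step 10
Reactants: 16 (4S,5S,6R,7S,10R)-4-hydroxyeudesman-6-yl (E)-3-[3-(tert-butyldimethylsilyloxy)-4-methoxyphenyl]prop-2-enoate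
Product: 17 (4S,5S,6R,7S,10R)-4-hydroxyeudesman-6-yl (E)-3-(3-hydroxy-4-methoxyphenyl)prop-2-enoate (target)
Conditions: HF·pyridine, pyridine/THF, 0 → 23 °C
Reagents that add atoms: none
Why: Fluoride cleavage of the aryl silyl ether under buffered conditions should leave the cinnamate ester, the E alkene and the tertiary alcohol intact.

**Compound list**
1 | 4-(propan-2-yl)cyclohexan-1-one | CC(C)C1CCC(=O)CC1 | starting material
2 | (±)-4-(propan-2-yl)cyclohex-2-en-1-one (cryptone) | CC(C)C1CCC(=O)C=C1 | intermediate
3 | 2-(3-chloropropyl)-2-methyl-1,3-dioxolane | CC1(CCCCl)OCCO1 | starting material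
4 | [3-(2-methyl-1,3-dioxolan-2-yl)propyl]magnesium chloride | CC1(CCC[Mg]Cl)OCCO1 | intermediate
5 | 1-[3-(2-methyl-1,3-dioxolan-2-yl)propyl]-4-(propan-2-yl)cyclohex-2-en-1-ol (racemic, both diastereomers) | CC(C)C1CCC(O)(CCCC2(C)OCCO2)C=C1 | intermediate
6 | (±)-3-[3-(2-methyl-1,3-dioxolan-2-yl)propyl]-6-(propan-2-yl)cyclohex-2-en-1-one | CC(C)C1CCC(CCCC2(C)OCCO2)=CC1=O | intermediate
7 | (±)-3-(4-oxopentyl)-6-(propan-2-yl)cyclohex-2-en-1-one | CC(C)C1CCC(CCCC(C)=O)=CC1=O | intermediate
8 | dimethylaluminium (3R)-3-methyl-3-(4-oxopentyl)-6-(propan-2-yl)cyclohex-1-en-1-olate (both C6 epimers) | C[Al](C)OC1=C[C@](C)(CCCC(C)=O)CCC1C(C)C | intermediate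
9 | (10R)-4-hydroxyeudesman-6-one, i.e. (4aR)-8-hydroxy-4a,8-dimethyl-2-(propan-2-yl)octahydronaphthalen-1(2H)-one, mixture of epimers at C4, C5 and C7 | O=C1C2[C@](C)(CCCC2(C)O)CCC1C(C)C | intermediate
10 | (4S,5R,7S,10R)-4-hydroxyeudesman-6-one (4β-OH, 5α-H, 7β-isopropyl, 10β-CH3; trans-fused) | O=C1[C@@H]2[C@](C)(CCC[C@]2(C)O)CC[C@H]1C(C)C | intermediate
11 | (4S,5S,6R,7S,10R)-eudesmane-4,6-diol (4β,6β-diol, 5α-H, 7β-isopropyl) | O[C@H]1[C@@H]2[C@](C)(CCC[C@]2(C)O)CC[C@H]1C(C)C | intermediate
12 | isoferulic acid, (E)-3-(3-hydroxy-4-methoxyphenyl)prop-2-enoic acid | COc1ccc(/C=C/C(=O)O)cc1O | starting material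
13 | tert-butyldimethylsilyl (E)-3-[3-(tert-butyldimethylsilyloxy)-4-methoxyphenyl]prop-2-enoate | COc1ccc(/C=C/C(=O)O[Si](C)(C)C(C)(C)C)cc1O[Si](C)(C)C(C)(C)C | intermediate
14 | (E)-3-[3-(tert-butyldimethylsilyloxy)-4-methoxyphenyl]prop-2-enoic acid | COc1ccc(/C=C/C(=O)O)cc1O[Si](C)(C)C(C)(C)C | intermediate
15 | (E)-3-[3-(tert-butyldimethylsilyloxy)-4-methoxyphenyl]prop-2-enoic 2,4,6-trichlorobenzoic anhydride | COc1ccc(/C=C/C(=O)OC(=O)c2c(Cl)cc(Cl)cc2Cl)cc1O[Si](C)(C)C(C)(C)C | intermediate
16 | (4S,5S,6R,7S,10R)-4-hydroxyeudesman-6-yl (E)-3-[3-(tert-butyldimethylsilyloxy)-4-methoxyphenyl]prop-2-enoate | COc1ccc(/C=C/C(=O)O[C@H]2[C@@H]3[C@](C)(CCC[C@]3(C)O)CC[C@H]2C(C)C)cc1O[Si](C)(C)C(C)(C)C | intermediate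
17 | (4S,5S,6R,7S,10R)-4-hydroxyeudesman-6-yl (E)-3-(3-hydroxy-4-methoxyphenyl)prop-2-enoate, i.e. (1R,2S,4aR,8S,8aS)-8-hydroxy-4a,8-dimethyl-2-(propan-2-yl)decahydronaphthalen-1-yl isoferulate | COc1ccc(/C=C/C(=O)O[C@H]2[C@@H]3[C@](C)(CCC[C@]3(C)O)CC[C@H]2C(C)C)cc1O | target

Total step count: 10. Longest linear sequence: 9 steps (steps 1–7, 9, 10).

**Steps most likely to fail**

1. Step 5 (proposed new method).
 - What may go wrong: methyl transfer from AlMe3 to the side-chain ketone in competition with the aldol closure; an aluminium enolate too unreactive to add to the ketone; loss of enantioselectivity for the C7 epimer that is mismatched with the catalyst.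
 - Fallback (known chemistry, stepwise; sets out from 6, comes back at 10): the ketal enone 6 is methylated under the same copper catalysis, now a plain asymmetric conjugate addition of AlMe3 to a 3-alkylcyclohex-2-enone with no free ketone present, to give (3R)-3-methyl-3-[3-(2-methyl-1,3-dioxolan-2-yl)propyl]-6-(propan-2-yl)cyclohexan-1-one F1. HCl (1 M aq.) in THF removes the dioxolane to give (3R)-3-methyl-3-(4-oxopentyl)-6-(propan-2-yl)cyclohexan-1-one F2. NaOMe in MeOH then effects the aldol closure of ring A and the equilibration in one operation and should give 10.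

2. Step 6.
 - What may go wrong: equilibration that stops at or favours the cis-fused or the C4-epimeric ketol; crossover through retro-aldol into the bridged aldol mode (side-chain C3 onto C6); β-elimination of water.
 - Fallback (sets out from 9, comes back at 11): thermodynamic control is replaced by face-selective reactions relayed from C10. TsOH (cat.) in toluene at reflux with removal of water should convert every isomer of 9 into (7S,10R)-eudesm-4-en-6-one F3, with C7 settling as the pseudo-equatorial β-isopropyl. NaBH4/CeCl3·7H2O in MeOH at −40 °C should reduce from the α face, away from 10-CH3, to (6R,7S,10R)-eudesm-4-en-6-ol F4. VO(acac)2/t-BuOOH in CH2Cl2 should epoxidise syn to the allylic hydroxyl to give 4β,5β-epoxyeudesman-6β-ol F5. LiAlH4 in THF at reflux should open the epoxide trans-diaxially (Fürst–Plattner), hydride entering at C5 from the α face, and give 11.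

3. Step 9.
 - What may go wrong: slow acylation of the axial 6β-hydroxyl, which is syn-diaxial to 10-CH3 and hydrogen-bonded to 4-OH, with competing decomposition of the mixed anhydride or elimination of the tertiary alcohol on heating.
 - Fallback (sets out from 11, comes back at 16): the cinnamate is built on the alcohol instead of being transferred to it. Diethylphosphonoacetic acid, DCC and DMAP in CH2Cl2 should acylate the 6β-hydroxyl through the small, highly electrophilic phosphonoketene to give (4S,5S,6R,7S,10R)-4-hydroxyeudesman-6-yl 2-(diethoxyphosphoryl)acetate F6. 3-(tert-Butyldimethylsilyloxy)-4-methoxybenzaldehyde F7 is made from isovanillin (TBSCl, imidazole, DMF). Horner–Wadsworth–Emmons olefination of F7 with F6 (LiCl, DBU, MeCN, 23 °C) should give the E ester 16.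

Further compounds
F1 | step 5 | (3R)-3-methyl-3-[3-(2-methyl-1,3-dioxolan-2-yl)propyl]-6-(propan-2-yl)cyclohexan-1-one (both C6 epimers) | O=C1C[C@](C)(CCCC2(C)OCCO2)CCC1C(C)C
F2 | step 5 | (3R)-3-methyl-3-(4-oxopentyl)-6-(propan-2-yl)cyclohexan-1-one (both C6 epimers) | O=C1C[C@](C)(CCCC(C)=O)CCC1C(C)C
F3 | step 6 | (7S,10R)-eudesm-4-en-6-one | O=C1C2=C(C)CCC[C@]2(C)CC[C@H]1C(C)C
F4 | step 6 | (6R,7S,10R)-eudesm-4-en-6-ol (6β-ol) | O[C@H]1C2=C(C)CCC[C@]2(C)CC[C@H]1C(C)C
F5 | step 6 | 4β,5β-epoxyeudesman-6β-ol (7β-isopropyl, 10β-CH3) | O[C@H]1[C@]23O[C@@]2(C)CCC[C@]3(C)CC[C@H]1C(C)C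
F6 | step 9 | (4S,5S,6R,7S,10R)-4-hydroxyeudesman-6-yl 2-(diethoxyphosphoryl)acetate | CCOP(=O)(OCC)CC(=O)O[C@H]1[C@@H]2[C@](C)(CCC[C@]2(C)O)CC[C@H]1C(C)C
F7 | step 9 | 3-(tert-butyldimethylsilyloxy)-4-methoxybenzaldehyde | COc1ccc(C=O)cc1O[Si](C)(C)C(C)(C)C
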